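**Retrosynthetic overview**
1. Zeylenone 12 ⇐ Mitsunobu benzoylation with inversion at allylic C5 of triol-enone 10 ⇐ desilylation and MnO2 oxidation at C2 of triol 8.
2. 8 ⇐ C6–OH-directed syn-osmylation of C1=C2 in diene 6 ⇐ C7 benzoylation, ester reduction and C5 silylation of cis-dihydrodiol 2.
3. 2 ⇐ ethyl benzoate 1 by toluene dioxygenase cis-dihydroxylation, which forms the C5–O and C6–O bonds.
4. Feature used: in the target ring (C1 quaternary carbinol bearing C7, C2 ketone, C3=C4, C5 benzoate carbon, C6 secondary carbinol) the contiguous C1, C6 and C5 are the ipso, ortho and meta carbons of a benzoate ester whose carboxyl carbon is C7, so O6 and O5 are the two oxygens of an arene cis-diol.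
5. Ring order: the single carbocycle is never closed; it is the benzene ring of 1, dearomatised in step 1 and afterwards only oxidised at C1 and C2.

Key step: step 1

Remark (assumption): the recombinant strain E. coli JM109(pDTG601), which overexpresses toluene dioxygenase, is taken as an available biocatalyst. Ring positions are cited with the target numbering given in line 4. TBS = tert-butyldimethylsilyl, TMEDA = N,N,N',N'-tetramethylethylenediamine, DIAD = diisopropyl azodicarboxylate.

**Route**

Step 1
Reactants: 1 ethyl benzoate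
Product: 2 ethyl (5S,6R)-5,6-dihydroxycyclohexa-1,3-diene-1-carboxylate
Conditions: E. coli JM109(pDTG601) whole cells expressing toluene dioxygenase, IPTG, glucose feed, air, mineral salts medium pH 7, 30 °C; EtOAc extraction of the cell-free broth
Reagents that add atoms: dioxygen, O=O
Why: The non-heme iron centre of toluene dioxygenase, supplied with two electrons from cellular NADH through its iron–sulfur cluster, binds O2 and transfers both oxygen atoms suprafacially to the ortho–meta bond of the arene (C6 and C5 of the target ring), releasing the cis-dihydrodiol. The closest known reaction type is the whole-cell toluene dioxygenase cis-dihydroxylation of monosubstituted benzenes, a substrate class that includes benzoate esters. No ring is closed: the benzene ring of 1 becomes the carbocycle of the target and the carboxyl carbon becomes C7. Both new stereocentres, C5 (S) and C6 (R), are set by the active-site pocket, which holds the substituted ring in one orientation towards the iron-bound oxygen; C6 is delivered with the spatial arrangement of the target and C5 as the epimer that step 8 inverts. The step needs ortho,meta regioselectivity, a single dihydroxylation and enantiofacial selectivity, all enforced by the enzyme and not by the substrate, while the conjugating ester should slow acid-promoted dehydration of the diene diol to phenols during isolation.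

Step 2
Reactants: 2 ethyl (5S,6R)-5,6-dihydroxycyclohexa-1,3-diene-1-carboxylate
Product: 3 ethyl (5S,6R)-5-[(tert-butyldimethylsilyl)oxy]-6-hydroxycyclohexa-1,3-diene-1-carboxylate
Conditions: TBSCl (1.05 equiv), imidazole, DMF, −20 to 0 °C
Reagents that add atoms: tert-butyldimethylsilyl chloride (TBSCl), CC(C)(C)[Si](C)(C)Cl
Why: Imidazole-mediated silyl ether formation should take place at the distal C5 hydroxyl, because the C6 hydroxyl is flanked by the ester-bearing sp2 carbon and engaged in a hydrogen bond to the ester carbonyl, and no stereocentre is touched.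

Step 3
Reactants: 3 ethyl (5S,6R)-5-[(tert-butyldimethylsilyl)oxy]-6-hydroxycyclohexa-1,3-diene-1-carboxylate
Product: 4 [(5S,6R)-5-[(tert-butyldimethylsilyl)oxy]-6-hydroxycyclohexa-1,3-dien-1-yl]methanol
Conditions: i-Bu2AlH (3.2 equiv), CH2Cl2, −78 to −40 °C; aqueous potassium sodium tartrate work-up
Reagents that add atoms: none
Why: Hydride 1,2-reduction of the conjugated ester with i-Bu2AlH should give the primary dienylic alcohol at low temperature without touching the diene or the silyl ether, the C6 hydroxyl being carried as its aluminium alkoxide and the neutral tartrate work-up avoiding acid-promoted aromatisation.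

Step 4
Reactants: 4 [(5S,6R)-5-[(tert-butyldimethylsilyl)oxy]-6-hydroxycyclohexa-1,3-dien-1-yl]methanol; 5 benzoyl chloride
Product: 6 [(5S,6R)-5-[(tert-butyldimethylsilyl)oxy]-6-hydroxycyclohexa-1,3-dien-1-yl]methyl benzoate
Conditions: BzCl (1.05 equiv), pyridine, CH2Cl2, −40 to −20 °C
Reagents that add atoms: benzoyl chloride (5), O=C(Cl)c1ccccc1
Why: Kinetically controlled acylation with one equivalent of benzoyl chloride should esterify the unhindered primary C7 hydroxyl in preference to the secondary C6 hydroxyl, which sits between the silyloxy-bearing C5 and the substituted C1.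

Step 5
Reactants: 6 [(5S,6R)-5-[(tert-butyldimethylsilyl)oxy]-6-hydroxycyclohexa-1,3-dien-1-yl]methyl benzoate
Product: 8 [(1R,2R,5S,6S)-5-[(tert-butyldimethylsilyl)oxy]-1,2,6-trihydroxycyclohex-3-en-1-yl]methyl benzoate, via C1,C2-cyclic osmate ester TMEDA chelate 7 (not isolated)
Conditions: OsO4 (1.05 equiv), TMEDA (1.1 equiv), CH2Cl2, −78 °C; then aqueous Na2SO3, THF, 40–50 °C
Reagents that add atoms: osmium tetroxide OsO4, O=[Os](=O)(=O)=O (both new hydroxyl oxygens); TMEDA, CN(C)CCN(C)C (held only in intermediate 7)
Why: In this hydrogen-bond-directed syn-dihydroxylation the OsO4·TMEDA complex, a strong hydrogen-bond acceptor, should be guided by the free allylic C6 hydroxyl to the adjacent trisubstituted C1=C2 bond and to the face carrying that hydroxyl in a concerted [3+2] addition, so that the new C1 and C2 carbinol centres are both set cis to the C6 hydroxyl while C3=C4, whose only allylic oxygen is the non-donating silyl ether, is left alone, after which sulfite reduces and hydrolyses the hexavalent osmium chelate 7.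

Step 6
Reactants: 8 [(1R,2R,5S,6S)-5-[(tert-butyldimethylsilyl)oxy]-1,2,6-trihydroxycyclohex-3-en-1-yl]methyl benzoate
Product: 9 [(1S,5S,6S)-5-[(tert-butyldimethylsilyl)oxy]-1,6-dihydroxy-2-oxocyclohex-3-en-1-yl]methyl benzoate
Conditions: activated MnO2 (excess), CH2Cl2, rt
Reagents that add atoms: none
Why: Chemoselective allylic alcohol oxidation with activated MnO2 should convert only the allylic C2 carbinol into the enone carbonyl, the non-allylic secondary C6 hydroxyl and the tertiary C1 hydroxyl being inert to this reagent, so the C2 stereocentre is removed on purpose and C1, C5 and C6 stay as set.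

Step 7
Reactants: 9 [(1S,5S,6S)-5-[(tert-butyldimethylsilyl)oxy]-1,6-dihydroxy-2-oxocyclohex-3-en-1-yl]methyl benzoate
Product: 10 [(1S,5S,6S)-1,5,6-trihydroxy-2-oxocyclohex-3-en-1-yl]methyl benzoate
Conditions: HF·pyridine, pyridine, THF, 0 °C to rt
Reagents that add atoms: none
Why: Fluoride-mediated desilylation under buffered acidic conditions should free the C5 hydroxyl without the benzoate migration or retro-aldol cleavage of the β-hydroxy ketone that a basic fluoride source could cause.

Step 8
Reactants: 10 [(1S,5S,6S)-1,5,6-trihydroxy-2-oxocyclohex-3-en-1-yl]methyl benzoate; 11 benzoic acid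
Product: 12 zeylenone, [(1S,5R,6S)-5-(benzoyloxy)-1,6-dihydroxy-2-oxocyclohex-3-en-1-yl]methyl benzoate
Conditions: PPh3, DIAD, BzOH, THF, −20 to 0 °C
Reagents that add atoms: benzoic acid (11), O=C(O)c1ccccc1
Why: In this Mitsunobu reaction the allylic C5 hydroxyl, the most accessible and SN2-reactive of the three (the C6 hydroxyl is neopentyl-like beside the quaternary C1 and the C1 hydroxyl is tertiary), should be activated as its oxyphosphonium salt and displaced by benzoate with inversion, turning the enzyme-set (5S) centre into the (5R) benzoate trans to the C6 hydroxyl, and because a cis-5,6-diol cannot close to an epoxide any dioxaphosphorane formed should open through the same allylic displacement.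

**Compound list**
1 | ethyl benzoate | CCOC(=O)c1ccccc1 | starting material
2 | ethyl (5S,6R)-5,6-dihydroxycyclohexa-1,3-diene-1-carboxylate | CCOC(=O)C1=CC=C[C@H](O)[C@@H]1O | intermediate
3 | ethyl (5S,6R)-5-[(tert-butyldimethylsilyl)oxy]-6-hydroxycyclohexa-1,3-diene-1-carboxylate | CCOC(=O)C1=CC=C[C@H](O[Si](C)(C)C(C)(C)C)[C@@H]1O | intermediate
4 | [(5S,6R)-5-[(tert-butyldimethylsilyl)oxy]-6-hydroxycyclohexa-1,3-dien-1-yl]methanol | OCC1=CC=C[C@H](O[Si](C)(C)C(C)(C)C)[C@@H]1O | intermediate
5 | benzoyl chloride | O=C(Cl)c1ccccc1 | starting material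
6 | [(5S,6R)-5-[(tert-butyldimethylsilyl)oxy]-6-hydroxycyclohexa-1,3-dien-1-yl]methyl benzoate | O=C(OCC1=CC=C[C@H](O[Si](C)(C)C(C)(C)C)[C@@H]1O)c1ccccc1 | intermediate
7 | C1,C2-cyclic osmate ester TMEDA chelate of 8 (hexavalent osmium, OsO2 unit bound to O1, O2 and both TMEDA nitrogens; not isolated) | O=C(OC[C@@]1(O[Os-2]23(=O)(=O)[N+](C)(C)CC[N+]2(C)C)[C@H](O3)C=C[C@H](O[Si](C)(C)C(C)(C)C)[C@@H]1O)c1ccccc1 | intermediate
8 | [(1R,2R,5S,6S)-5-[(tert-butyldimethylsilyl)oxy]-1,2,6-trihydroxycyclohex-3-en-1-yl]methyl benzoate | O=C(OC[C@@]1(O)[C@H](O)C=C[C@H](O[Si](C)(C)C(C)(C)C)[C@@H]1O)c1ccccc1 | intermediate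
9 | [(1S,5S,6S)-5-[(tert-butyldimethylsilyl)oxy]-1,6-dihydroxy-2-oxocyclohex-3-en-1-yl]methyl benzoate | O=C(OC[C@@]1(O)C(=O)C=C[C@H](O[Si](C)(C)C(C)(C)C)[C@@H]1O)c1ccccc1 | intermediate
10 | [(1S,5S,6S)-1,5,6-trihydroxy-2-oxocyclohex-3-en-1-yl]methyl benzoate | O=C(OC[C@@]1(O)C(=O)C=C[C@H](O)[C@@H]1O)c1ccccc1 | intermediate
11 | benzoic acid | O=C(O)c1ccccc1 | starting material
12 | zeylenone, [(1S,5R,6S)-5-(benzoyloxy)-1,6-dihydroxy-2-oxocyclohex-3-en-1-yl]methyl benzoate | O=C(OC[C@@]1(O)C(=O)C=C[C@@H](OC(=O)c2ccccc2)[C@@H]1O)c1ccccc1 | target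

**Step count**
Total: 8 steps. Longest linear sequence: 8 steps (1 → 12); benzoyl chloride 5 and benzoic acid 11 enter as commercial materials.

**Steps most likely to fail**

Step 8 (Mitsunobu on the unprotected triol). The risk is loss of site selectivity among the three hydroxyls, or elimination or SN2' pathways from the activated γ-oxygenated enone. The fallback removes the selectivity question with a protecting group. Setting out from 9, the cis C1/C6 diol would be masked with 2-methoxypropene and PPTS in CH2Cl2 to give the 1,6-O-isopropylidene acetal of 9 F1. HF·pyridine would then free the only remaining hydroxyl to give the 5-hydroxy acetonide F2. A Mitsunobu reaction (PPh3, DIAD, benzoic acid 11) on this mono-alcohol would give 1,6-O-isopropylidene zeylenone F3. Aqueous trifluoroacetic acid at 0 °C would remove the acetonide and return to the route at the target 12.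

Step 5 (directed osmylation of the diene). The risk is poor regiocontrol (attack at C3=C4) or poor facial control (attack anti to the C6 hydroxyl). The fallback replaces osmylation by a metal-alkoxide-bound oxidant that can only reach the alkene of the allylic alcohol. Setting out from 6, a vanadium-catalysed hydroxyl-directed epoxidation (VO(acac)2 cat., t-BuOOH, CH2Cl2, 0 °C) would place the epoxide oxygen on C1=C2 syn to the C6 hydroxyl and give the syn-1,2-epoxy alcohol F4. Acid-catalysed hydrolysis (cat. HClO4, THF–H2O, 0 °C) should open the vinyl epoxide at the allylic C2 with inversion, leaving the C1–O bond and therefore the C1 configuration intact, to give the 2-epi-triol F5. MnO2 would then oxidise the allylic C2 carbinol, which erases the C2 configuration, and rejoin the route at 9.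

Step 2 (regioselective monosilylation). The risk is silylation at C6 or at both hydroxyls, or silyl migration between the cis oxygens. The fallback differentiates the oxygens through a cyclic 1,3-diol protecting group instead of steric bias. Setting out from 2, excess i-Bu2AlH would give the triol [(5S,6R)-5,6-dihydroxycyclohexa-1,3-dien-1-yl]methanol F6. t-Bu2Si(OTf)2 with 2,6-lutidine in DMF should bridge O6 and O7 as the six-membered C6,C7-O-di-tert-butylsilylene acetal F7, the 1,3-diol being preferred over the cis-1,2-diol as in the 3',5'-protection of ribonucleosides, so that only the C5 hydroxyl stays free. TBSCl and imidazole would give the C5 TBS ether of the silylene acetal F8. Brief treatment with HF·pyridine at 0 °C should cleave the cyclic silylene selectively and return to the route at 4.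

**Further compounds**
F1 | step 8 | 1,6-O-isopropylidene acetal of 9, [(1S,5S,6S)-5-[(tert-butyldimethylsilyl)oxy]-1,6-(isopropylidenedioxy)-2-oxocyclohex-3-en-1-yl]methyl benzoate | O=C(OC[C@@]1(OC(C)(C)O2)C(=O)C=C[C@H](O[Si](C)(C)C(C)(C)C)[C@@H]12)c1ccccc1
F2 | step 8 | 5-hydroxy acetonide, [(1S,5S,6S)-5-hydroxy-1,6-(isopropylidenedioxy)-2-oxocyclohex-3-en-1-yl]methyl benzoate | O=C(OC[C@@]1(OC(C)(C)O2)C(=O)C=C[C@H](O)[C@@H]12)c1ccccc1
F3 | step 8 | 1,6-O-isopropylidene zeylenone, [(1S,5R,6S)-5-(benzoyloxy)-1,6-(isopropylidenedioxy)-2-oxocyclohex-3-en-1-yl]methyl benzoate | O=C(OC[C@@]1(OC(C)(C)O2)C(=O)C=C[C@@H](OC(=O)c3ccccc3)[C@@H]12)c1ccccc1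
F4 | step 5 | syn-1,2-epoxy alcohol, [(1S,2R,5S,6S)-5-[(tert-butyldimethylsilyl)oxy]-1,2-epoxy-6-hydroxycyclohex-3-en-1-yl]methyl benzoate | O=C(OC[C@@]1(O2)[C@H]2C=C[C@H](O[Si](C)(C)C(C)(C)C)[C@@H]1O)c1ccccc1
F5 | step 5 | 2-epi-triol, [(1R,2S,5S,6S)-5-[(tert-butyldimethylsilyl)oxy]-1,2,6-trihydroxycyclohex-3-en-1-yl]methyl benzoate | O=C(OC[C@@]1(O)[C@@H](O)C=C[C@H](O[Si](C)(C)C(C)(C)C)[C@@H]1O)c1ccccc1
F6 | step 2 | triol [(5S,6R)-5,6-dihydroxycyclohexa-1,3-dien-1-yl]methanol | OCC1=CC=C[C@H](O)[C@@H]1O
F7 | step 2 | C6,C7-O-di-tert-butylsilylene acetal, (8S,8aR)-2,2-di-tert-butyl-8,8a-dihydro-4H-benzo[d][1,3,2]dioxasilin-8-ol | CC(C)(C)[Si]3(C(C)(C)C)OCC1=CC=C[C@H](O)[C@@H]1O3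
F8 | step 2 | C5 TBS ether of the silylene acetal, (8S,8aR)-2,2-di-tert-butyl-8-[(tert-butyldimethylsilyl)oxy]-8,8a-dihydro-4H-benzo[d][1,3,2]dioxasiline | CC(C)(C)[Si]3(C(C)(C)C)OCC1=CC=C[C@H](O[Si](C)(C)C(C)(C)C)[C@@H]1O3
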